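You are about to cut the free catalyst to half of Monday's charge and stop at 30 min, so work out one number first.

in all of them: left-handed substrate 0.29 M; right-handed substrate 0.29 M; racemization catalyst 43 mM

| charge | solid reagent | free catalyst | remark | time |
|---|---|---|---|---|
| Monday's | 0.87 M | 92 mM | run made earlier |  |
| flask | 0.870 M | 46 mM |  | 30 min |

Monday's run (percent of the left-handed substrate and right-handed substrate together charged)

| time / min | left-handed substrate / % | right-handed substrate / % | left-handed product / % |
|---|---|---|---|
| 0.500 | 54 | 50 | 2 |
| 1.50 | 45 | 48 | 2 |
| 3.00 | 40 | 50 | 15 |
| 4.00 | 31 | 44 | 20 |
| 6.00 | 22 | 50 | 30 |

(scatter of a reading: 2 percentage points)

- free catalyst is single-handed; left-handed substrate and right-handed substrate are mirror images of each other, charged as a racemate, each of them at the stated concentration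
- as a solid, counted per litre of solution: solid reagent
- at the start none of the solid reagent is in solution
- an excess is the difference of the two amounts in percent of their sum
- an excess is below zero if the other one leads
- no earlier run changes the charge of free catalyst; that part of a forecast is a guess

* part of the left-handed substrate and right-handed substrate charged together that has reacted at 30 min
* excess of left-handed product over right-handed product in the product at 30 min
* excess of right-handed substrate over left-handed substrate among what is left of the two at 30 min

Monday's left-handed substrate falls along a nearly straight line (zero order, as a reading), from 54% to 22% of the charge between 0.500 min and 6.00 min. Freeze that slope, and the left-handed share of the charge lasts 8.59 min on Monday's catalyst. That is the first rung. No earlier run changes the free catalyst, so it is my guess that the slope follows it. On that guess this flask has 17.2 min as its emptying time, the time a straight fall takes to use up the left-handed share.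

Since that is shorter than the stop, I expect left-handed product and right-handed substrate to lead in this flask at 30 min. The second rung is the right-handed substrate. It reads 50% first and 50% last, but a fall within the scatter of 2 percentage points can hide in 6.00 min, and over 30 min that becomes 10 points of the charge. My reckoning is therefore the left-handed share reacted, plus perhaps a right-handed loss of about that size.

The forecast says 55% reacted (46% to 68%), product excess 97% (88% to 100%) and substrate excess 90% (68% to 100%), holding that the right-handed substrate “barely reacts and racemization is slow”.

The flask gives 65.2% reacted, product excess 71.7% and substrate excess 91.1%.

    partner + free catalyst + left-handed substrate → free catalyst + left-handed product (k = 21.0 /M²/min)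
    partner + free catalyst + right-handed substrate → free catalyst + right-handed product (k = 0.900 /M²/min)
    left-handed substrate + racemization catalyst ⇌ right-handed substrate + racemization catalyst, rate k3*[racemization catalyst]*[left-handed substrate] forward; the back reaction follows from the equilibrium constant (k = 0.240 /M/min)
    racemization catalyst ⇌ dormant form (K = 0.390, k = 0.00770 /min)
    solid reagent ⇌ partner, rate k5*(cs5 - [partner]) while solid is left; crystals form when [partner] > cs5 (solubility = 0.280 M, k = 0.210 /min)

Against the emptying time of 17.2 min, the straight line gives 6.40% of left-handed substrate at 15.0 min, and this flask holds 8.92%. With 0.028 M of free catalyst the emptying time comes to 28.2 min, and that neighbour holds 3.92% at 30 min. In this flask at 30 min, making left-handed product uses left-handed substrate 28 times faster than the forward racemization step loses it, and that making by itself gives the left-handed substrate a half-life of 2.8 min. Of its own charge, this flask then keeps 3.1% of the left-handed substrate against 67% of the right-handed.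

The earlier runs and the new flask are simulated with made-up constants, and the scatter is random.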